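The six-membered ring C1–C2–C3–C4–C5–C8 of the target (bicyclo[3.2.1]octane numbering: C1 methyl bridgehead, C5 prenyl bridgehead, C8 bridging ketone) is an acylphloroglucinol at a higher oxidation level. Its two-carbon bridge C6–C7 joins the two carbons flanking the C8 oxygen, and the C7 carbinol is exo, syn to that oxygen. The aromatic acylphloroglucinol is therefore assembled first, 2-methylbut-3-en-2-ol is hung on its C8 oxygen through a diisopropylsilyl ketal, and oxidation with PhI(OAc)2 lets the vinyl group add across C1 and C5. This one operation forms C1–C7 and C5–C6, closes the cyclopentanone and sets three stereocentres; fluoride then frees the tertiary alcohol.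

Key step: step 5

Assumption: (2R)-2-methylbutanoic acid is bought in high enantiomeric purity; the locants C1–C8 are those of the bicyclic target and are kept for the same carbons in the aromatic intermediates (C3 carries the acyl group, C2 and C4 the chelating hydroxyls, C8 the oxygen between methyl and prenyl).

Step 1
Reactants: 1 2-methylbenzene-1,3,5-triol; 2 (2R)-2-methylbutanoic acid
Product: 4 (2R)-2-methyl-1-(2,4,6-trihydroxy-3-methylphenyl)butan-1-one, via (2R)-2-methylbutanoyl chloride 3 (not isolated)
Conditions: 2, (COCl)2, cat. DMF, CH2Cl2, 0 °C → rt; then 1, AlCl3, PhNO2/CH2Cl2, 0 °C → rt; aq HCl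
Reagents that add atoms: none
Why: Friedel–Crafts acylation of the strongly activated triol should occur at one of its two equivalent free ring carbons and stop after one acyl group; no stereocentre is formed, and the low temperature is chosen so that the α-stereocentre brought in with 2 is not enolised.

Step 2
Reactants: 4 (2R)-2-methyl-1-(2,4,6-trihydroxy-3-methylphenyl)butan-1-one; 5 1-bromo-3-methylbut-2-ene
Product: 6 (2R)-2-methyl-1-[2,4,6-trihydroxy-3-methyl-5-(3-methylbut-2-en-1-yl)phenyl]butan-1-one
Conditions: 5 (1 equiv), 10% aq KOH, 0 °C
Reagents that add atoms: none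
Why: C-alkylation of the phloroglucinol phenoxide (SN2 at the primary allylic bromide) in water, where the solvated oxygens are poor nucleophiles, should go to C5, the only unsubstituted ring carbon; no stereocentre is formed.

Step 3
Reactants: 7 2-methylbut-3-en-2-ol; 8 dichlorodi(propan-2-yl)silane
Product: 10 chloro[(2-methylbut-3-en-2-yl)oxy]di(propan-2-yl)silane, via lithium 2-methylbut-3-en-2-olate 9 (not isolated)
Conditions: 7, n-BuLi, THF, −78 °C; added to 8 (3 equiv), THF, −78 °C → rt; distillation
Reagents that add atoms: none
Why: Nucleophilic substitution at silicon by the tertiary lithium alkoxide replaces one chloride, and the excess of 8 together with the bulk of the first alkoxy group should prevent a second substitution.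

Step 4
Reactants: 6 (2R)-2-methyl-1-[2,4,6-trihydroxy-3-methyl-5-(3-methylbut-2-en-1-yl)phenyl]butan-1-one; 10 chloro[(2-methylbut-3-en-2-yl)oxy]di(propan-2-yl)silane
Product: 11 (2R)-1-[2,6-dihydroxy-3-methyl-5-(3-methylbut-2-en-1-yl)-4-({[(2-methylbut-3-en-2-yl)oxy]di(propan-2-yl)silyl}oxy)phenyl]-2-methylbutan-1-one
Conditions: 10 (1.1 equiv), imidazole, DMF, 0 °C → rt
Reagents that add atoms: none
Why: Imidazole-promoted silyl ether formation (substitution at silicon) should occur at the hydroxyl para to the acyl group, which is the most acidic one and the only one outside the hydrogen-bonded ketone chelate, so that the C8 oxygen carries the tether.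

Step 5
Reactants: 11 (2R)-1-[2,6-dihydroxy-3-methyl-5-(3-methylbut-2-en-1-yl)-4-({[(2-methylbut-3-en-2-yl)oxy]di(propan-2-yl)silyl}oxy)phenyl]-2-methylbutan-1-one
Product: 12 (1S,5S,7S)-7-[2-({(acetyloxy)di(propan-2-yl)silyl}oxy)propan-2-yl]-2-hydroxy-1-methyl-3-[(2R)-2-methylbutanoyl]-5-(3-methylbut-2-en-1-yl)bicyclo[3.2.1]oct-2-ene-4,8-dione
Conditions: PhI(OAc)2 (1.05 equiv), (CF3)2CHOH/CH2Cl2 1:4, 0.005 M, −40 °C → 0 °C; evaporation, crude used directly
Reagents that add atoms: (diacetoxyiodo)benzene, CC(=O)OI(OC(C)=O)c1ccccc1
Why: Proposed new method: ligand exchange of a chelating hydroxyl (on C2 or C4) at trivalent iodine and loss of iodobenzene should give a phenoxonium ion with its charge on C1, C3 and C5, best seen as a 2-silyloxyallyl cation C1–C8–C5 flanked by the enolised acyl-dione, to which the tethered vinyl group adds asynchronously, CH2 (C6) to C5 and the internal carbon (C7) to C1, before acetate takes the silicon off the C8 silyloxocarbenium ion, which unveils the bridging ketone and leaves an acetoxysilyl ether on the carbinol oxygen. The closest known reactions are the cationic (5+2) cycloadditions of phenoxonium and quinone monoketal cations with alkenes to bicyclo[3.2.1]octenediones, intramolecular carbon-tethered cases included, and the (3+2) additions of 2-oxyallyl cations to alkenes; untested are the phloroglucinol-derived cation and delivery of the alkene from the oxygen of the central carbon through a siloxane. The cyclopentanone ring (C1–C8–C5–C6–C7) is closed by intramolecular cycloaddition, both new bonds going to the two carbons ortho to the tether oxygen across a transient seven-membered siloxane ring (C8–O–Si–O–C–C7–C1). C1 and C5 are set together because the two-carbon bridge must span one ring face, and C7 is set exo because its carbinol carbon is still tied to the C8 oxygen when the C1–C7 bond forms. The step needs C7 to join C1 and not C5, which the tether should secure: the ring carbon joined to C7 must hold its substituent between the gem-dimethyl carbinol carbon and the diisopropylsilyl group, possible for methyl but crowded for prenyl; the prenyl alkene, though more electron-rich, cannot bridge two ring carbons without a bridgehead cation, and high dilution in a fluoroalcohol keeps acetate and intermolecular partners out. No element of the substrate distinguishes the two ring faces, so the (1R,5R,7R) diastereomer should form alongside and is removed after step 6.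

Step 6
Reactants: 12 (1S,5S,7S)-7-[2-({(acetyloxy)di(propan-2-yl)silyl}oxy)propan-2-yl]-2-hydroxy-1-methyl-3-[(2R)-2-methylbutanoyl]-5-(3-methylbut-2-en-1-yl)bicyclo[3.2.1]oct-2-ene-4,8-dione
Product: 13 (1S,5S,7S)-2-hydroxy-7-(2-hydroxypropan-2-yl)-1-methyl-3-[(2R)-2-methylbutanoyl]-5-(3-methylbut-2-en-1-yl)bicyclo[3.2.1]oct-2-ene-4,8-dione
Conditions: HF·pyridine, pyridine, THF, 0 °C → rt; preparative HPLC on a chiral stationary phase
Reagents that add atoms: none
Why: Fluoride attacks silicon and should cleave both Si–O bonds of the acetoxysilyl ether (desilylation) in a buffered, non-basic medium that avoids alkoxide addition to the strained bridging ketone; no stereocentre is touched, and the (1R,5R,7R) diastereomer carried over from step 5 is removed in the chiral-phase separation.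

Compound list
1 | 2-methylbenzene-1,3,5-triol | Cc1c(O)cc(O)cc1O | starting material
2 | (2R)-2-methylbutanoic acid | CC[C@@H](C)C(=O)O | starting material
3 | (2R)-2-methylbutanoyl chloride | CC[C@@H](C)C(Cl)=O | intermediate
4 | (2R)-2-methyl-1-(2,4,6-trihydroxy-3-methylphenyl)butan-1-one | CC[C@@H](C)C(=O)c1c(O)c(C)c(O)cc1O | intermediate
5 | 1-bromo-3-methylbut-2-ene | CC(C)=CCBr | starting material
6 | (2R)-2-methyl-1-[2,4,6-trihydroxy-3-methyl-5-(3-methylbut-2-en-1-yl)phenyl]butan-1-one | CC[C@@H](C)C(=O)c1c(O)c(C)c(O)c(CC=C(C)C)c1O | intermediate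
7 | 2-methylbut-3-en-2-ol | CC(C)(O)C=C | starting material
8 | dichlorodi(propan-2-yl)silane | CC(C)[Si](Cl)(Cl)C(C)C | starting material
9 | lithium 2-methylbut-3-en-2-olate | [Li+].[O-]C(C)(C)C=C | intermediate
10 | chloro[(2-methylbut-3-en-2-yl)oxy]di(propan-2-yl)silane | CC(C)[Si](Cl)(OC(C)(C)C=C)C(C)C | intermediate
11 | (2R)-1-[2,6-dihydroxy-3-methyl-5-(3-methylbut-2-en-1-yl)-4-({[(2-methylbut-3-en-2-yl)oxy]di(propan-2-yl)silyl}oxy)phenyl]-2-methylbutan-1-one | CC[C@@H](C)C(=O)c1c(O)c(C)c(O[Si](C(C)C)(C(C)C)OC(C)(C)C=C)c(CC=C(C)C)c1O | intermediate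
12 | (1S,5S,7S)-7-[2-({(acetyloxy)di(propan-2-yl)silyl}oxy)propan-2-yl]-2-hydroxy-1-methyl-3-[(2R)-2-methylbutanoyl]-5-(3-methylbut-2-en-1-yl)bicyclo[3.2.1]oct-2-ene-4,8-dione | CC[C@@H](C)C(=O)C1=C(O)[C@@]2(C)C(=O)[C@](CC=C(C)C)(C[C@@H]2C(C)(C)O[Si](OC(C)=O)(C(C)C)C(C)C)C1=O | intermediate
13 | (1S,5S,7S)-2-hydroxy-7-(2-hydroxypropan-2-yl)-1-methyl-3-[(2R)-2-methylbutanoyl]-5-(3-methylbut-2-en-1-yl)bicyclo[3.2.1]oct-2-ene-4,8-dione (CNP0201042.1) | CC[C@@H](C)C(=O)C1=C(O)[C@@]2(C)C(=O)[C@](CC=C(C)C)(C[C@@H]2C(C)(C)O)C1=O | target

Total step count: 6. Longest linear sequence: 5 steps (1 or 2 → 4 → 6 → 11 → 12 → 13).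

Steps most likely to fail

Step 5 (key step, proposed new method). The alkene may add the wrong way round, with C7 going to the prenyl-bearing ring carbon. The cation may lose a proton from the methyl group or the prenyl CH2 and collapse through a quinone methide, or be captured by acetate. A 1,2-methyl shift may occur in the developing C7 cation, and the enolised trione may be oxidised further by excess oxidant. The missing face discrimination halves the throughput in any case. The fallback uses known chemistry and closes the ring by a radical instead of a cation. Starting from 6, a second C-alkylation with 5 (NaOMe, MeOH, 0 °C) dearomatises the ring at C5 and gives the gem-diprenyl dienone F1; the isomer alkylated at C1 is removed by chromatography. Oxidation of the enolised dione of F1 with Mn(OAc)3 in AcOH under O2 generates the carbon radical at C1, which closes the five-membered ring by 5-exo addition to one of the C5 prenyl groups. Dioxygen traps the resulting tertiary radical and gives the tertiary hydroperoxide F2. Reduction of F2 with PPh3 returns to the route at 13. This sequence controls neither the ring face nor, fully, the exo position of the carbinol, so 13 is isolated from its stereoisomers by the same chiral-phase HPLC.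

Step 4. Silylation may occur at a chelating hydroxyl or twice, or not at all because both partners are hindered; the tertiary alkoxy group may also exchange at silicon. The fallback replaces the chloride at silicon by a hydride and sets out from 7 and 6. Alcohol 7 is silylated with chlorodi(propan-2-yl)silane (imidazole, CH2Cl2), which is far less hindered than 8, to give the alkoxy hydrosilane F3. F3 is then joined to the most acidic hydroxyl of 6 by KOtBu-catalysed dehydrogenative Si–O coupling (THF, rt, loss of H2), which returns to the route at 11.

Step 1. Configuration at the acyl α-carbon may erode through enolisation of the acyl chloride or of the ketone–AlCl3 complex, and O-acylation may occur without rearrangement; the ratio of enantiomers of 4 is checked by chiral HPLC. The fallback avoids an acylium ion and sets out from 1 and 2. Triol 1 is converted into its tris(methoxymethyl) ether F4 (MOMCl, iPr2NEt, CH2Cl2). Acid chloride 3, made from 2 as in step 1, is turned into the Weinreb amide F5 (MeNHOMe·HCl, pyridine, CH2Cl2, 0 °C). F4 is lithiated between two methoxymethoxy groups (n-BuLi, THF, 0 °C) to the aryllithium F6, which adds once to F5 and gives the protected ketone F7. HCl in MeOH at rt removes the three acetals and returns to the route at 4.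

Further compounds
F1 | step 5 | 3,5-dihydroxy-4-methyl-2-[(2R)-2-methylbutanoyl]-6,6-bis(3-methylbut-2-en-1-yl)cyclohexa-2,4-dien-1-one | CC[C@@H](C)C(=O)C1=C(O)C(C)=C(O)C(CC=C(C)C)(CC=C(C)C)C1=O
F2 | step 5 | (1S,5S,7S)-7-(2-hydroperoxypropan-2-yl)-2-hydroxy-1-methyl-3-[(2R)-2-methylbutanoyl]-5-(3-methylbut-2-en-1-yl)bicyclo[3.2.1]oct-2-ene-4,8-dione | CC[C@@H](C)C(=O)C1=C(O)[C@@]2(C)C(=O)[C@](CC=C(C)C)(C[C@@H]2C(C)(C)OO)C1=O
F3 | step 4 | [(2-methylbut-3-en-2-yl)oxy]di(propan-2-yl)silane | CC(C)[SiH](OC(C)(C)C=C)C(C)C
F4 | step 1 | 1,3,5-tris(methoxymethoxy)-2-methylbenzene | COCOc1cc(OCOC)c(C)c(OCOC)c1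
F5 | step 1 | (2R)-N-methoxy-N,2-dimethylbutanamide | CC[C@@H](C)C(=O)N(C)OC
F6 | step 1 | [2,4,6-tris(methoxymethoxy)-3-methylphenyl]lithium | [Li]c1c(OCOC)cc(OCOC)c(C)c1OCOC
F7 | step 1 | (2R)-2-methyl-1-[2,4,6-tris(methoxymethoxy)-3-methylphenyl]butan-1-one | CC[C@@H](C)C(=O)c1c(OCOC)cc(OCOC)c(C)c1OCOC
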